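Retrosynthesis (C1 = lactone carbonyl, ring atoms C1–C13 and O13): cut the C6–CH3 bond (Negishi on an alkenyl iodide), the C6≡C7 bond of a ring alkyne (ring-closing alkyne metathesis), the O13–C1 ester, C2–C3 (aldol), C10–C11 (Suzuki–Miyaura) and C8–C9 (enolate alkylation).
Forward: alcohol 18 (C7–C13) and acid 30 (C1–C6) are joined as an ester; the 14-membered lactone, the only ring of the target, then closes between the two methyl-capped alkynes. A transient O3–Si–C6 siloxane ring, iodination, methylation, oxidation of C3 and acetal hydrolysis follow.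
Stereochemistry: C4 from α-D-isosaccharino-1,4-lactone; C13 from methyl (S)-2-hydroxybutanoate; C8 and C2 from the (R)-4-benzyloxazolidinone auxiliary (alkylation and syn-aldol, C3 being a temporary carbinol); 11Z from anti-carbomagnesiation; 6Z from cis Si–H addition.
Enabling feature: in the 14-membered ring the C6=C7 olefin is flanked by sp3 C5 and C8 and lies three atoms from O3 (O3–C3–C4–C5–C6). It can therefore be closed as a ring alkyne and then take up H and Si cis from a tether on O3, which fixes C6 as the methyl-bearing carbon and the ring-cis geometry.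

Key step: step 21

Remark: macrocycles are named as pentadecan-13-olides (ring atoms C1 to C13 and O13, C14–C15 = ethyl), "acetonide" always means the dioxolane joining O4 and the oxygen of the C4 hydroxymethyl group, and α-D-isosaccharino-1,4-lactone 19 is taken as a bought carbohydrate (otherwise one operation from lactose and Ca(OH)2).

Step 1
Reactants: 1 (4R)-4-benzyl-3-propanoyl-1,3-oxazolidin-2-one; 2 2,3-dibromoprop-1-ene
Product: 4 (4R)-4-benzyl-3-[(2S)-4-bromo-2-methylpent-4-enoyl]-1,3-oxazolidin-2-one, via sodium Z-enolate 3 (not isolated)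
Conditions: NaN(SiMe3)2, THF, −78 °C; then 2, −78 to −45 °C
Reagents that add atoms: none
Why: Evans asymmetric alkylation: the chelated sodium Z-enolate should be allylated on the face opposite the benzyl group, which sets the future C8 as (S).

Step 2
Reactants: 4 alkylated imide
Product: 5 (2S)-4-bromo-2-methylpent-4-en-1-ol
Conditions: LiBH4, MeOH (1 equiv), Et2O, 0 °C
Reagents that add atoms: none
Why: Reductive cleavage of the N-acyloxazolidinone by borohydride should release the primary alcohol and the auxiliary without touching the alkenyl bromide or the α-stereocentre.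

Step 3
Reactants: 5 bromo alcohol
Product: 6 (2S)-4-bromo-2-methylpent-4-enal
Conditions: Dess–Martin periodinane, NaHCO3, CH2Cl2, 0 °C to rt
Reagents that add atoms: none
Why: Dess–Martin oxidation under bicarbonate buffer is non-enolising, so the α-branched aldehyde should form without epimerisation and is used crude.

Step 4
Reactants: 6 bromo aldehyde
Product: 7 (4S)-2-bromo-4-methylhex-1-en-5-yne
Conditions: dimethyl (1-diazo-2-oxopropyl)phosphonate, K2CO3, MeOH, 0 °C to rt
Reagents that add atoms: dimethyl (1-diazo-2-oxopropyl)phosphonate, CC(=O)C(=[N+]=[N-])P(=O)(OC)OC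
Why: Ohira–Bestmann (Seyferth–Gilbert) homologation: the diazophosphonate anion adds to the aldehyde and the alkylidene carbene rearranges to the terminal alkyne under carbonate conditions mild enough for the α-centre and the alkenyl bromide.

Step 5
Reactants: 7 terminal alkyne
Product: 9 (4S)-2-bromo-4-methylhept-1-en-5-yne, via lithium acetylide 8 (not isolated)
Conditions: LiN(SiMe3)2, THF, −78 °C; then MeOTf, −78 °C
Reagents that add atoms: methyl trifluoromethanesulfonate, COS(=O)(=O)C(F)(F)F
Why: Acetylide alkylation: the amide base deprotonates only the terminal alkyne and methyl triflate caps it at −78 °C, where the alkenyl bromide is inert.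

Step 6
Reactants: 10 methyl (2S)-2-hydroxybutanoate
Product: 11 methyl (2S)-2-[(tert-butyldimethylsilyl)oxy]butanoate
Conditions: tBuMe2SiCl, imidazole, DMF, rt
Reagents that add atoms: tert-butyldimethylsilyl chloride, CC(C)(C)[Si](C)(C)Cl
Why: Silyl ether formation protects the secondary hydroxyl for the hydride reduction that follows.

Step 7
Reactants: 11 silyloxy ester
Product: 13 (3S)-3-[(tert-butyldimethylsilyl)oxy]pent-1-yne, via silyloxy aldehyde 12 (not isolated)
Conditions: iBu2AlH, CH2Cl2, −78 °C; then MeOH, K2CO3, dimethyl (1-diazo-2-oxopropyl)phosphonate, −78 °C to rt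
Reagents that add atoms: dimethyl (1-diazo-2-oxopropyl)phosphonate, CC(=O)C(=[N+]=[N-])P(=O)(OC)OC
Why: One-pot half-reduction and Ohira–Bestmann homologation: the aluminium hemiacetal holds the aldehyde oxidation level at −78 °C and the aldehyde released by methanol is trapped at once, so C13 should keep its configuration.

Step 8
Reactants: 13 silyloxy alkyne
Product: 14 (3S)-pent-1-yn-3-ol
Conditions: Bu4NF, THF, 0 °C to rt
Reagents that add atoms: none
Why: Fluoride desilylation frees the propargylic hydroxyl that has to direct the carbometalation; the volatile alcohol is isolated by distillation.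

Step 9
Reactants: 14 (3S)-pent-1-yn-3-ol
Product: 16 (1Z,3S)-1-iodo-2-methylpent-1-en-3-ol, via alkenylmagnesium chelate 15 (not isolated)
Conditions: MeMgBr (3 equiv), CuI (10 mol%), Et2O, −10 °C to rt; then I2, −78 to 0 °C
Reagents that add atoms: methylmagnesium bromide, C[Mg]Br; iodine, [I][I]
Why: Copper-catalysed anti-carbomagnesiation of the propargylic alkoxide should place methyl on C12 and magnesium on C11 in a five-membered chelate, and iodinolysis with retention then gives the Z-iodide in which iodine is cis to C13.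

Step 10
Reactants: 9 alkenyl bromide; 16 Z-iodo alcohol
Product: 18 (3S,4Z,8S)-4,8-dimethyl-6-methylideneundec-4-en-9-yn-3-ol, via alkenylboronate 17 (not isolated)
Conditions: B2pin2, PdCl2(PPh3)2 (3 mol%), PPh3, KOPh, toluene, 50 °C; then 16, aq. K3PO4, DMF, 60 °C
Reagents that add atoms: none
Why: One-pot Miyaura borylation and Suzuki–Miyaura coupling: both palladium steps go with retention at sp2 carbon, so the C10–C11 bond of the 2-substituted diene should form with the 11Z geometry intact and the free hydroxyl tolerated.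

Step 11
Reactants: 19 α-D-isosaccharino-1,4-lactone
Product: 20 (5S,8S)-8-(hydroxymethyl)-2,2-dimethyl-1,3,7-trioxaspiro[4.4]nonan-6-one
Conditions: Me2C(OMe)2, acetone, TsOH (cat.), rt
Reagents that add atoms: 2,2-dimethoxypropane, COC(C)(C)OC
Why: Acid-catalysed acetonide formation should engage the only 1,2-diol (the tertiary hydroxyl and its CH2OH) as a spiro dioxolane and leave the 5-hydroxyl free.

Step 12
Reactants: 20 lactone acetonide
Product: 21 (4S)-4-[(2S)-2,3-dihydroxypropyl]-N-methoxy-N,2,2-trimethyl-1,3-dioxolane-4-carboxamide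
Conditions: MeNH(OMe)·HCl, AlMe3, CH2Cl2, 0 °C to rt
Reagents that add atoms: N,O-dimethylhydroxylamine hydrochloride, CNOC.Cl
Why: Aluminium amide aminolysis of the lactone gives the N-methoxy-N-methylamide and unmasks the terminal 1,2-diol, which is carried on at once to prevent relactonisation.

Step 13
Reactants: 21 amide diol
Product: 22 (4S)-N-methoxy-N,2,2-trimethyl-4-(2-oxoethyl)-1,3-dioxolane-4-carboxamide
Conditions: NaIO4, THF/H2O, 0 °C
Reagents that add atoms: none
Why: Periodate glycol cleavage excises the terminal carbon and leaves the aldehyde carbon that becomes C6.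

Step 14
Reactants: 22 amide aldehyde
Product: 23 (4S)-N-methoxy-N,2,2-trimethyl-4-(prop-2-yn-1-yl)-1,3-dioxolane-4-carboxamide
Conditions: dimethyl (1-diazo-2-oxopropyl)phosphonate, K2CO3, MeOH, 0 °C to rt
Reagents that add atoms: dimethyl (1-diazo-2-oxopropyl)phosphonate, CC(=O)C(=[N+]=[N-])P(=O)(OC)OC
Why: Ohira–Bestmann homologation gives the terminal alkyne, and the adjacent quaternary centre cannot epimerise.

Step 15
Reactants: 23 terminal alkyne amide
Product: 25 (4S)-4-(but-2-yn-1-yl)-N-methoxy-N,2,2-trimethyl-1,3-dioxolane-4-carboxamide, via lithium acetylide 24 (not isolated)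
Conditions: LiN(SiMe3)2, THF, −78 °C; then MeOTf, −78 °C
Reagents that add atoms: methyl trifluoromethanesulfonate, COS(=O)(=O)C(F)(F)F
Why: Acetylide alkylation with a non-nucleophilic amide base and methyl triflate caps the alkyne without attack on the N-methoxy-N-methylamide.

Step 16
Reactants: 25 butynyl amide
Product: 26 (4S)-4-(but-2-yn-1-yl)-2,2-dimethyl-1,3-dioxolane-4-carbaldehyde
Conditions: iBu2AlH, THF, −78 °C; aq. KNaC4H4O6
Reagents that add atoms: none
Why: Hydride half-reduction of the N-methoxy-N-methylamide stops at the chelated aluminium hemiaminal and gives the non-enolisable α-alkoxy aldehyde on work-up.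

Step 17
Reactants: 26 quaternary aldehyde; 1 (4R)-4-benzyl-3-propanoyl-1,3-oxazolidin-2-one
Product: 28 (4R)-4-benzyl-3-[(2R,3R)-3-[(4S)-4-(but-2-yn-1-yl)-2,2-dimethyl-1,3-dioxolan-4-yl]-3-hydroxy-2-methylpropanoyl]-1,3-oxazolidin-2-one, via dibutylboron Z-enolate 27 (not isolated)
Conditions: Bu2BOTf, Et3N, CH2Cl2, −78 to 0 °C; then 26, −78 to 0 °C; H2O2, pH 7 buffer, MeOH
Reagents that add atoms: none
Why: Evans syn-aldol: the Z-boron enolate adds through a chair Zimmerman–Traxler transition state on the face dictated by the auxiliary, which sets C2 as (R) and the temporary C3 carbinol as (R).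

Step 18
Reactants: 28 aldol adduct
Product: 29 (4R)-4-benzyl-3-[(2R,3R)-3-[(4S)-4-(but-2-yn-1-yl)-2,2-dimethyl-1,3-dioxolan-4-yl]-2-methyl-3-(triethylsilyloxy)propanoyl]-1,3-oxazolidin-2-one
Conditions: Et3SiOTf, 2,6-lutidine, CH2Cl2, −78 to 0 °C
Reagents that add atoms: triethylsilyl trifluoromethanesulfonate, CC[Si](CC)(CC)OS(=O)(=O)C(F)(F)F
Why: Silylation with the silyl triflate caps the crowded C3 hydroxyl, so that the acid can be activated and the metathesis catalyst meets no protic group.

Step 19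
Reactants: 29 silylated imide
Product: 30 (2R,3R)-3-[(4S)-4-(but-2-yn-1-yl)-2,2-dimethyl-1,3-dioxolan-4-yl]-2-methyl-3-(triethylsilyloxy)propanoic acid
Conditions: LiOH, H2O2, THF/H2O, 0 °C; Na2SO3; HCl to pH 4
Reagents that add atoms: hydrogen peroxide (as LiOOH), OO
Why: Hydroperoxide attacks the exocyclic imide carbonyl selectively (auxiliary cleavage), so the acid should be obtained and the auxiliary released without epimerising C2.

Step 20
Reactants: 30 C1–C6 acid; 18 C7–C13 alcohol
Product: 32 (3S,4Z,8S)-4,8-dimethyl-6-methylideneundec-4-en-9-yn-3-yl (2R,3R)-3-[(4S)-4-(but-2-yn-1-yl)-2,2-dimethyl-1,3-dioxolan-4-yl]-2-methyl-3-(triethylsilyloxy)propanoate, via mixed anhydride 31 (not isolated)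
Conditions: 2,4,6-Cl3C6H2COCl, Et3N, toluene, rt; then 18, DMAP, rt
Reagents that add atoms: none
Why: Yamaguchi esterification: DMAP transfers the aliphatic acyl group of the mixed anhydride to the hindered allylic alcohol, forming the O13–C1 bond with C2 and C13 unchanged.

Step 21
Reactants: 32 seco diyne ester
Product: 33 (2R,3R,4S,8S,11Z,13S)-4-hydroxy-4-(hydroxymethyl)-2,8,12-trimethyl-10-methylidene-3-(triethylsilyloxy)pentadec-11-en-6-yn-13-olide acetonide (14-membered cycloalkyne)
Conditions: Mo(≡CC6H4OMe-4)(OSiPh3)3 (10 mol%), 5 Å molecular sieves, toluene (2 mM), 80 °C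
Reagents that add atoms: none
Why: The molybdenum alkylidyne adds to one methyl-capped alkyne in a [2+2] sense to give a metallacyclobutadiene, cycloreversion expels but-2-yne and leaves a substrate-bound alkylidyne, and the same sequence on the second alkyne forms the C6≡C7 bond, the sieves taking up but-2-yne to drive the equilibrium. The closest known reaction type is ring-closing alkyne metathesis of methyl-capped diyne esters with triarylsilanolate molybdenum alkylidynes. The one ring formed is the 14-membered lactone, closed head-to-tail between the C6 and C7 alkyne termini with the new triple bond inside the ring. No stereocentre is created, and C2, C3, C4, C8 and C13 are spectators. The step needs alkyne-over-alkene selectivity, which the alkylidyne provides because it does not engage the diene, the ester, the silyl ether or the acetal. It also needs ring closure over oligomerisation, which high dilution and the absence of any acidic proton (C3 is a silyl ether here, not yet the β-keto ester) should secure.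

Step 22
Reactants: 33 cycloalkyne silyl ether
Product: 34 (2R,3R,4S,8S,11Z,13S)-3,4-dihydroxy-4-(hydroxymethyl)-2,8,12-trimethyl-10-methylidenepentadec-11-en-6-yn-13-olide acetonide
Conditions: HF·pyridine, pyridine, THF, 0 °C to rt
Reagents that add atoms: none
Why: Buffered fluoride desilylation cleaves only the triethylsilyl ether, exposing O3 for the tether while acetonide, lactone, alkyne and diene stay intact.

Step 23
Reactants: 34 cycloalkyne alcohol
Product: 36 O3–SiMe2–C6 bridged (6E)-alkenylsiloxane of the 14-membered lactone acetonide (2R,3R,4S,8S,11Z,13S), via dimethylsilyl ether 35 (not isolated)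
Conditions: (HMe2Si)2NH, NH4Cl (cat.), 60 °C, then evaporate; Pt2[(CH2=CHSiMe2)2O]3 (2 mol%), THF (5 mM), rt to 45 °C
Reagents that add atoms: 1,1,3,3-tetramethyldisilazane, C[SiH](C)N[SiH](C)C
Why: Silylation followed by platinum-catalysed intramolecular hydrosilylation: cis addition of Si–H in the exo-dig mode from O3 should close an oxasilacyclohexane, put silicon on C6 and hydrogen on C7 and so fix the ring-cis C6=C7 geometry.

Step 24
Reactants: 36 alkenylsiloxane
Product: 38 (2R,3R,4S,6E,8S,11Z,13S)-3,4-dihydroxy-4-(hydroxymethyl)-6-iodo-2,8,12-trimethyl-10-methylidenepentadeca-6,11-dien-13-olide acetonide, via silyl-capped iodide 37 (not isolated)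
Conditions: N-iodosuccinimide, 2,6-lutidine, (CF3)2CHOH, 0 °C; then HF·pyridine, THF, 0 °C
Reagents that add atoms: N-iodosuccinimide, O=C1CCC(=O)N1I
Why: Iododesilylation: iodonium should attack the silicon-bearing carbon of the most nucleophilic π-bond (β-silyl stabilisation) and silicon leave with retention, after which fluoride frees O3.

Step 25
Reactants: 38 alkenyl iodide
Product: 39 (2R,3R,4S,6Z,8S,11Z,13S)-3,4-dihydroxy-4-(hydroxymethyl)-2,6,8,12-tetramethyl-10-methylidenepentadeca-6,11-dien-13-olide acetonide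
Conditions: ZnMe2, Pd(PPh3)4 (5 mol%), THF, 0 °C to rt
Reagents that add atoms: dimethylzinc, C[Zn]C
Why: Negishi coupling: oxidative addition to the alkenyl iodide (expected to outpace ionisation of the hindered allylic ester) and methyl transfer from zinc go with retention, installing the C6 methyl with 6Z geometry.

Step 26
Reactants: 39 C3 carbinol
Product: 40 (2R,4S,6Z,8S,11Z,13S)-4-hydroxy-4-(hydroxymethyl)-2,6,8,12-tetramethyl-10-methylidene-3-oxopentadeca-6,11-dien-13-olide acetonide
Conditions: Dess–Martin periodinane, NaHCO3, CH2Cl2, 0 °C to rt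
Reagents that add atoms: none
Why: Dess–Martin oxidation of the C3 carbinol under bicarbonate buffer should give the β-keto lactone without enolising C2.

Step 27
Reactants: 40 β-keto lactone acetonide
Product: 41 (2R,4S,6Z,8S,11Z,13S)-4-hydroxy-4-(hydroxymethyl)-2,6,8,12-tetramethyl-10-methylidene-3-oxopentadeca-6,11-dien-13-olide (CNP0240796.3)
Conditions: AcOH/H2O (4:1), 40 °C
Reagents that add atoms: none
Why: Acid-catalysed acetal hydrolysis should release the C4 hydroxyl and the hydroxymethyl group under conditions too mild to enolise C2, isomerise the diene or open the lactone.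

Compound list
1 | (4R)-4-benzyl-3-propanoyl-1,3-oxazolidin-2-one | CCC(=O)N1[C@H](Cc2ccccc2)COC1=O | starting material
2 | 2,3-dibromoprop-1-ene | C=C(Br)CBr | starting material
3 | sodium (1Z)-1-[(4R)-4-benzyl-2-oxo-1,3-oxazolidin-3-yl]prop-1-en-1-olate | C/C=C(\[O-])N1[C@H](Cc2ccccc2)COC1=O.[Na+] | intermediate
4 | (4R)-4-benzyl-3-[(2S)-4-bromo-2-methylpent-4-enoyl]-1,3-oxazolidin-2-one | O=C(N1[C@H](Cc2ccccc2)COC1=O)[C@@H](C)CC(Br)=C | intermediate
5 | (2S)-4-bromo-2-methylpent-4-en-1-ol | OC[C@@H](C)CC(Br)=C | intermediate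
6 | (2S)-4-bromo-2-methylpent-4-enal | O=C[C@@H](C)CC(Br)=C | intermediate
7 | (4S)-2-bromo-4-methylhex-1-en-5-yne | C#C[C@@H](C)CC(Br)=C | intermediate
8 | lithium (3S)-5-bromo-3-methylhex-5-en-1-yn-1-ide | [Li]C#C[C@@H](C)CC(Br)=C | intermediate
9 | (4S)-2-bromo-4-methylhept-1-en-5-yne | CC#C[C@@H](C)CC(Br)=C | intermediate
10 | methyl (2S)-2-hydroxybutanoate | CC[C@H](O)C(=O)OC | starting material
11 | methyl (2S)-2-[(tert-butyldimethylsilyl)oxy]butanoate | CC[C@H](O[Si](C)(C)C(C)(C)C)C(=O)OC | intermediate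
12 | (2S)-2-[(tert-butyldimethylsilyl)oxy]butanal | CC[C@H](O[Si](C)(C)C(C)(C)C)C=O | intermediate
13 | (3S)-3-[(tert-butyldimethylsilyl)oxy]pent-1-yne | CC[C@H](O[Si](C)(C)C(C)(C)C)C#C | intermediate
14 | (3S)-pent-1-yn-3-ol | CC[C@H](O)C#C | intermediate
15 | (5S)-5-ethyl-4-methyl-2,5-dihydro-1,2-oxamagnesole (chelated alkenylmagnesium alkoxide) | CC[C@@H]1O[Mg]C=C1C | intermediate
16 | (1Z,3S)-1-iodo-2-methylpent-1-en-3-ol | I/C=C(/C)[C@H](CC)O | intermediate
17 | 4,4,5,5-tetramethyl-2-[(4S)-4-methylhept-1-en-5-yn-2-yl]-1,3,2-dioxaborolane | CC#C[C@@H](C)CC(=C)B1OC(C)(C)C(C)(C)O1 | intermediate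
18 | (3S,4Z,8S)-4,8-dimethyl-6-methylideneundec-4-en-9-yn-3-ol | CC#C[C@@H](C)CC(=C)/C=C(/C)[C@H](CC)O | intermediate
19 | α-D-isosaccharino-1,4-lactone, (3S,5S)-3-hydroxy-3,5-bis(hydroxymethyl)oxolan-2-one | O=C1O[C@H](CO)C[C@]1(O)CO | starting material
20 | (5S,8S)-8-(hydroxymethyl)-2,2-dimethyl-1,3,7-trioxaspiro[4.4]nonan-6-one | O=C1O[C@H](CO)C[C@]12COC(C)(C)O2 | intermediate
21 | (4S)-4-[(2S)-2,3-dihydroxypropyl]-N-methoxy-N,2,2-trimethyl-1,3-dioxolane-4-carboxamide | CON(C)C(=O)[C@@]1(COC(C)(C)O1)C[C@H](O)CO | intermediate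
22 | (4S)-N-methoxy-N,2,2-trimethyl-4-(2-oxoethyl)-1,3-dioxolane-4-carboxamide | CON(C)C(=O)[C@@]1(COC(C)(C)O1)CC=O | intermediate
23 | (4S)-N-methoxy-N,2,2-trimethyl-4-(prop-2-yn-1-yl)-1,3-dioxolane-4-carboxamide | CON(C)C(=O)[C@@]1(COC(C)(C)O1)CC#C | intermediate
24 | lithium 3-[(4S)-4-[methoxy(methyl)carbamoyl]-2,2-dimethyl-1,3-dioxolan-4-yl]prop-1-yn-1-ide | CON(C)C(=O)[C@@]1(COC(C)(C)O1)CC#C[Li] | intermediate
25 | (4S)-4-(but-2-yn-1-yl)-N-methoxy-N,2,2-trimethyl-1,3-dioxolane-4-carboxamide | CON(C)C(=O)[C@@]1(COC(C)(C)O1)CC#CC | intermediate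
26 | (4S)-4-(but-2-yn-1-yl)-2,2-dimethyl-1,3-dioxolane-4-carbaldehyde | O=C[C@@]1(COC(C)(C)O1)CC#CC | intermediate
27 | (4R)-4-benzyl-3-[(1Z)-1-(dibutylboranyloxy)prop-1-en-1-yl]-1,3-oxazolidin-2-one | C/C=C(\OB(CCCC)CCCC)N1[C@H](Cc2ccccc2)COC1=O | intermediate
28 | (4R)-4-benzyl-3-[(2R,3R)-3-[(4S)-4-(but-2-yn-1-yl)-2,2-dimethyl-1,3-dioxolan-4-yl]-3-hydroxy-2-methylpropanoyl]-1,3-oxazolidin-2-one | O=C(N1[C@H](Cc2ccccc2)COC1=O)[C@H](C)[C@@H](O)[C@@]1(COC(C)(C)O1)CC#CC | intermediate
29 | (4R)-4-benzyl-3-[(2R,3R)-3-[(4S)-4-(but-2-yn-1-yl)-2,2-dimethyl-1,3-dioxolan-4-yl]-2-methyl-3-(triethylsilyloxy)propanoyl]-1,3-oxazolidin-2-one | O=C(N1[C@H](Cc2ccccc2)COC1=O)[C@H](C)[C@@H](O[Si](CC)(CC)CC)[C@@]1(COC(C)(C)O1)CC#CC | intermediate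
30 | (2R,3R)-3-[(4S)-4-(but-2-yn-1-yl)-2,2-dimethyl-1,3-dioxolan-4-yl]-2-methyl-3-(triethylsilyloxy)propanoic acid | OC(=O)[C@H](C)[C@@H](O[Si](CC)(CC)CC)[C@@]1(COC(C)(C)O1)CC#CC | intermediate
31 | mixed anhydride of 30 with 2,4,6-trichlorobenzoic acid | O=C(OC(=O)c1c(Cl)cc(Cl)cc1Cl)[C@H](C)[C@@H](O[Si](CC)(CC)CC)[C@@]1(COC(C)(C)O1)CC#CC | intermediate
32 | (3S,4Z,8S)-4,8-dimethyl-6-methylideneundec-4-en-9-yn-3-yl (2R,3R)-3-[(4S)-4-(but-2-yn-1-yl)-2,2-dimethyl-1,3-dioxolan-4-yl]-2-methyl-3-(triethylsilyloxy)propanoate | CC#C[C@@H](C)CC(=C)/C=C(/C)[C@H](CC)OC(=O)[C@H](C)[C@@H](O[Si](CC)(CC)CC)[C@@]1(COC(C)(C)O1)CC#CC | intermediate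
33 | (2R,3R,4S,8S,11Z,13S)-4-hydroxy-4-(hydroxymethyl)-2,8,12-trimethyl-10-methylidene-3-(triethylsilyloxy)pentadec-11-en-6-yn-13-olide acetonide | C=C1/C=C(/C)[C@H](CC)OC(=O)[C@H](C)[C@@H](O[Si](CC)(CC)CC)[C@@]2(COC(C)(C)O2)CC#C[C@@H](C)C1 | intermediate
34 | (2R,3R,4S,8S,11Z,13S)-3,4-dihydroxy-4-(hydroxymethyl)-2,8,12-trimethyl-10-methylidenepentadec-11-en-6-yn-13-olide acetonide | C=C1/C=C(/C)[C@H](CC)OC(=O)[C@H](C)[C@@H](O)[C@@]2(COC(C)(C)O2)CC#C[C@@H](C)C1 | intermediate
35 | 3-O-dimethylsilyl ether of 34 | C=C1/C=C(/C)[C@H](CC)OC(=O)[C@H](C)[C@@H](O[SiH](C)C)[C@@]2(COC(C)(C)O2)CC#C[C@@H](C)C1 | intermediate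
36 | (2R,3R,4S,6E,8S,11Z,13S)-3,4-dihydroxy-4-(hydroxymethyl)-2,8,12-trimethyl-10-methylidenepentadeca-6,11-dien-13-olide acetonide with O3 and C6 bridged by SiMe2 (1-oxa-2-silacyclohexane) | C=C1/C=C(/C)[C@H](CC)OC(=O)[C@H](C)[C@H]2O[Si](C)(C)/C(C[C@]23COC(C)(C)O3)=C/[C@@H](C)C1 | intermediate
37 | 3-O-[(1,1,1,3,3,3-hexafluoropropan-2-yloxy)dimethylsilyl] ether of 38 | C=C1/C=C(/C)[C@H](CC)OC(=O)[C@H](C)[C@@H](O[Si](C)(C)OC(C(F)(F)F)C(F)(F)F)[C@@]2(COC(C)(C)O2)C/C([I])=C\[C@@H](C)C1 | intermediate
38 | (2R,3R,4S,6E,8S,11Z,13S)-3,4-dihydroxy-4-(hydroxymethyl)-6-iodo-2,8,12-trimethyl-10-methylidenepentadeca-6,11-dien-13-olide acetonide | C=C1/C=C(/C)[C@H](CC)OC(=O)[C@H](C)[C@@H](O)[C@@]2(COC(C)(C)O2)C/C([I])=C\[C@@H](C)C1 | intermediate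
39 | (2R,3R,4S,6Z,8S,11Z,13S)-3,4-dihydroxy-4-(hydroxymethyl)-2,6,8,12-tetramethyl-10-methylidenepentadeca-6,11-dien-13-olide acetonide | C=C1/C=C(/C)[C@H](CC)OC(=O)[C@H](C)[C@@H](O)[C@@]2(COC(C)(C)O2)C/C(C)=C\[C@@H](C)C1 | intermediate
40 | (2R,4S,6Z,8S,11Z,13S)-4-hydroxy-4-(hydroxymethyl)-2,6,8,12-tetramethyl-10-methylidene-3-oxopentadeca-6,11-dien-13-olide acetonide | C=C1/C=C(/C)[C@H](CC)OC(=O)[C@H](C)C(=O)[C@@]2(COC(C)(C)O2)C/C(C)=C\[C@@H](C)C1 | intermediate
41 | (2R,4S,6Z,8S,11Z,13S)-4-hydroxy-4-(hydroxymethyl)-2,6,8,12-tetramethyl-10-methylidene-3-oxopentadeca-6,11-dien-13-olide (CNP0240796.3) | C=C1/C=C(/C)[C@H](CC)OC(=O)[C@H](C)C(=O)[C@@](O)(CO)C/C(C)=C\[C@@H](C)C1 | target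

Total step count: 27 (each one-pot sequence counted once). Longest linear sequence: 17 steps (steps 11 to 27).

Steps most likely to fail

Step 23. Silylation of the crowded O3 may stay incomplete, or delivery of silicon from O3 may be outrun by side reactions of the Si–H group. The fallback moves the tether to the homopropargylic O4, the classical five-membered exo-dig case. Setting out from 34, aqueous acetic acid hydrolyses the acetonide to the cycloalkyne triol F1. (HMe2Si)2NH converts all three hydroxyls into the tris(dimethylsilyl) ether F2, and the same platinum catalyst should deliver silicon from O4 to C6 to give the spiro alkenylsiloxane F3 (delivery from O3 or from the primary oxygen is also exo and also ends on C6). Excess N-iodosuccinimide in (CF3)2CHOH gives the silyl-capped iodide F4, and HF·pyridine strips all silicon to the iodo triol F5. Me2C(OMe)2 with pyridinium p-toluenesulfonate then closes the terminal acetonide again, which returns to the route at 38.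

Step 24. Iodination of the conjugated diene may compete with ipso-substitution, or bond rotation in the β-silyl cation may erode the 6E geometry. The fallback uses no silicon and no strongly electrophilic iodine source. Setting out from 33, Cp2Zr(H)Cl (THF, rt) should add H and Zr cis, with zirconium on the less hindered C6 (C7 carries the branched C8), to give the alkenylzirconocene chloride F6. Iodine at −78 °C should cleave the C–Zr bond with retention far faster than it attacks the diene, giving the iodide silyl ether F7. HF·pyridine as in step 22 removes the triethylsilyl group and returns to the route at 38.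

Step 21. Oligomerisation or stalled catalyst turnover at the α-branched C7 alkyne may take the place of ring closure. The fallback forms C6≡C7 between the fragments and closes the ring at the ester. Setting out from 18 and 29, 18 is capped with Me3SiCl and imidazole as the trimethylsilyl ether F8. Alkyne cross-metathesis of 29 with an excess of F8, under the same molybdenum alkylidyne and 5 Å molecular sieves, gives the open-chain alkyne F9 with loss of but-2-yne. LiOH/H2O2 removes the auxiliary and, in the same operation, the labile trimethylsilyl ether to give the seco hydroxy acid F10. Macrolactonisation with 2-methyl-6-nitrobenzoic anhydride and DMAP at high dilution forms the O13–C1 bond and returns to the route at 33.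

Further compounds
F1 | step 23 | (2R,3R,4S,8S,11Z,13S)-3,4-dihydroxy-4-(hydroxymethyl)-2,8,12-trimethyl-10-methylidenepentadec-11-en-6-yn-13-olide (cycloalkyne triol) | C=C1/C=C(/C)[C@H](CC)OC(=O)[C@H](C)[C@@H](O)[C@@](O)(CO)CC#C[C@@H](C)C1
F2 | step 23 | tris(dimethylsilyl) ether of F1 (O3, O4 and the primary oxygen) | C=C1/C=C(/C)[C@H](CC)OC(=O)[C@H](C)[C@@H](O[SiH](C)C)[C@@](O[SiH](C)C)(CO[SiH](C)C)CC#C[C@@H](C)C1
F3 | step 23 | spiro (6E)-alkenylsiloxane with O4 and C6 bridged by SiMe2 (1-oxa-2-silacyclopentane), O3 and the primary oxygen as dimethylsilyl ethers | C=C1/C=C(/C)[C@H](CC)OC(=O)[C@H](C)[C@@H](O[SiH](C)C)[C@]2(CO[SiH](C)C)O[Si](C)(C)/C(C2)=C/[C@@H](C)C1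
F4 | step 23 | (6E)-6-iodo triol carrying O4–SiMe2–OCH(CF3)2 and two O–SiHMe2 groups (silyl-capped iodide) | C=C1/C=C(/C)[C@H](CC)OC(=O)[C@H](C)[C@@H](O[SiH](C)C)[C@@](O[Si](C)(C)OC(C(F)(F)F)C(F)(F)F)(CO[SiH](C)C)C/C([I])=C\[C@@H](C)C1
F5 | step 23 | (2R,3R,4S,6E,8S,11Z,13S)-3,4-dihydroxy-4-(hydroxymethyl)-6-iodo-2,8,12-trimethyl-10-methylidenepentadeca-6,11-dien-13-olide (iodo triol) | C=C1/C=C(/C)[C@H](CC)OC(=O)[C@H](C)[C@@H](O)[C@@](O)(CO)C/C([I])=C\[C@@H](C)C1
F6 | step 24 | C6 chlorobis(cyclopentadienyl)zirconium alkenyl derived from 33 by cis H–Zr addition (6E) | C=C1/C=C(/C)[C@H](CC)OC(=O)[C@H](C)[C@@H](O[Si](CC)(CC)CC)[C@@]2(COC(C)(C)O2)C/C([Zr](Cl)(C3C=CC=C3)C3C=CC=C3)=C\[C@@H](C)C1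
F7 | step 24 | 3-O-triethylsilyl ether of 38 | C=C1/C=C(/C)[C@H](CC)OC(=O)[C@H](C)[C@@H](O[Si](CC)(CC)CC)[C@@]2(COC(C)(C)O2)C/C([I])=C\[C@@H](C)C1
F8 | step 21 | trimethylsilyl ether of 18 | CC#C[C@@H](C)CC(=C)/C=C(/C)[C@H](CC)O[Si](C)(C)C
F9 | step 21 | open-chain C6≡C7 cross-metathesis product (N-acyloxazolidinone, 3-OSiEt3, 13-OSiMe3, acetonide) | O=C(N1[C@H](Cc2ccccc2)COC1=O)[C@H](C)[C@@H](O[Si](CC)(CC)CC)[C@@]1(COC(C)(C)O1)CC#C[C@@H](C)CC(=C)/C=C(/C)[C@H](CC)O[Si](C)(C)C
F10 | step 21 | seco hydroxy acid (3-OSiEt3, 13-OH, acetonide, C6≡C7) | OC(=O)[C@H](C)[C@@H](O[Si](CC)(CC)CC)[C@@]1(COC(C)(C)O1)CC#C[C@@H](C)CC(=C)/C=C(/C)[C@H](CC)O
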